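**Retrosynthetic overview**
1. Feature: the furan-2,5-dione ring is read as two acyl units joined across its C3=C4 alkene. Chain-bearing C3 with C2=O is Cα/C1 of an 18-carbon fatty acid oxygenated at C17. Methyl-bearing C4 with its CH3 and C5=O is a pyruvate unit.
2. Last disconnection: the ring acyl–O bond, the ring alkene and the acetate all trace back to one open-chain 2-hydroxy-2-methyl-3-alkylsuccinic acid (Ac2O dehydration). This five-membered anhydride is the only ring and is closed last.
3. Key disconnection: the C–C bond between the two future alkene carbons, made by aldol addition of the lithium enolate of methyl (S)-17-(TBSO)octadecanoate to the ketone of methyl pyruvate.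
4. The C18 ester is cut at C11–C12, a B-alkyl Suzuki–Miyaura coupling of a C7 borane with methyl 11-bromoundecanoate.
5. C16–C18 and the (S)-carbinol come from (S)-propylene oxide, because a methyl/n-alkyl ketone gives too little steric bias for a dependable asymmetric reduction.

Key step: step 4

Remark on the chemistry: the tether between the carbinol carbon and the ring is read as fourteen CH2 groups and the carbinol as (S). No step breaks a bond at this carbon, so the optical purity of commercial (S)-propylene oxide fixes that of the target.

**Step 1**
Reactants: 1 (S)-propylene oxide; 2 but-3-enylmagnesium bromide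
Product: 4 (2S)-hept-6-en-2-ol, via bromomagnesium alkoxide 3 (not isolated)
Conditions: CuI (10 mol %), THF, −30 → 0 °C; aq. NH4Cl
Reagents that add atoms: none
Why: Copper-catalysed Grignard opening of a terminal epoxide is an SN2 attack at the unsubstituted CH2, so no bond to the stereocentre breaks and the (S) configuration of 1 passes into 4 (the new CH2R branch keeps the CIP rank of the old ring CH2O, so the descriptor stays S).

**Step 2**
Reactants: 4 (2S)-hept-6-en-2-ol
Product: 5 tert-butyl[(2S)-hept-6-en-2-yloxy]dimethylsilane
Conditions: TBSCl, imidazole, DMF, rt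
Reagents that add atoms: tert-butyldimethylsilyl chloride, CC(C)(C)[Si](C)(C)Cl
Why: Imidazole-promoted O-silylation removes the one acidic proton that would consume base in step 4 and touches neither the stereocentre nor the alkene.

**Step 3**
Reactants: 5 tert-butyl[(2S)-hept-6-en-2-yloxy]dimethylsilane; 6 methyl 11-bromoundecanoate
Product: 8 methyl (17S)-17-(tert-butyldimethylsilyloxy)octadecanoate, via B-alkyl-9-BBN borane 7 (not isolated)
Conditions: 9-BBN-H (0.5 M in THF), 0 °C → rt; then 6, Pd(OAc)2 (4 mol %), PCy3 (8 mol %), K3PO4·H2O, THF, rt
Reagents that add atoms: none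
Why: Anti-Markovnikov hydroboration puts boron on the terminal carbon, and the B-alkyl Suzuki–Miyaura coupling with an unactivated primary alkyl bromide is known under Pd(OAc)2/PCy3, where the bulky electron-rich phosphine speeds oxidative addition and lets reductive elimination outrun β-hydride elimination, while hydrated K3PO4 at room temperature spares the methyl ester and the silyl ether.

**Step 4**
Reactants: 8 methyl (17S)-17-(tert-butyldimethylsilyloxy)octadecanoate; 9 methyl pyruvate
Product: 12 dimethyl 2-hydroxy-2-methyl-3-[(15S)-15-(tert-butyldimethylsilyloxy)hexadecyl]butanedioate (diastereomer mixture at C2/C3), via lithium enolate 10 (not isolated), via lithium aldolate 11 (not isolated)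
Conditions: LiN(iPr)2 (LDA, commercial solution, 1.05 equiv), THF, 8 added to the base at −78 °C, → −40 °C, → −78 °C; 9 (freshly distilled, 1.5 equiv), −78 °C; AcOH/THF quench at −78 °C
Reagents that add atoms: none
Why: LiN(iPr)2 removes one α-proton of 8 irreversibly to give enolate 10 (chain trans to OLi as expected for kinetic deprotonation in THF, although the geometry has no bearing on the outcome), whose α-carbon adds to the ketone carbonyl of 9 through a lithium-bridged chair-like six-membered (Zimmerman–Traxler-type) transition state to give aldolate 11, which is protonated cold to 12. The closest known reaction type is the directed crossed aldol addition of a preformed ester lithium enolate to an α-keto ester, which is established for long-chain fatty esters and pyruvates. The step makes one C–C bond, the one joining the two future ring-alkene carbons, and it closes no ring. The two new stereocentres (C2 and C3 of the succinate) form without control and need none, because both become sp2 in step 7, and the distant (S)-carbinol carbon takes no part. The selectivity needed is chemoselectivity for ketone addition over proton transfer from the pyruvate CH3 and over acyl substitution at either ester; it rests on the ketone being the most electrophilic site next to its ester, on complete enolisation before 9 arrives, on fast addition of excess 9 at −78 °C, and on the acidic quench at that temperature, which also blocks retro-aldol cleavage. Brief warming to −40 °C keeps the waxy ester dissolved during enolisation, inverse addition suppresses Claisen self-condensation, and the TBS ether at C17 offers nothing that an amide base or an enolate can attack.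

**Step 5**
Reactants: 12 dimethyl 2-hydroxy-2-methyl-3-[(15S)-15-(tert-butyldimethylsilyloxy)hexadecyl]butanedioate
Product: 13 dimethyl 2-hydroxy-3-[(15S)-15-hydroxyhexadecyl]-2-methylbutanedioate
Conditions: p-TsOH·H2O (10 mol %), MeOH/CH2Cl2, rt
Reagents that add atoms: none
Why: Acid-catalysed methanolysis of a secondary TBS ether cleaves only the Si–O bond, so the carbinol keeps its configuration, the methyl esters can only exchange degenerately with the solvent, and the tertiary α-hydroxy ester carbon is too electron-poor to ionise.

**Step 6**
Reactants: 13 dimethyl 2-hydroxy-3-[(15S)-15-hydroxyhexadecyl]-2-methylbutanedioate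
Product: 15 2-hydroxy-3-[(15S)-15-hydroxyhexadecyl]-2-methylbutanedioic acid, via disodium dicarboxylate 14 (not isolated)
Conditions: NaOH (2 M aq.), THF/MeOH, 55 °C; then 1 M HCl to pH 2, 0 °C
Reagents that add atoms: sodium hydroxide, [Na+].[OH-]
Why: Saponification by acyl–oxygen cleavage needs gentle heating because both esters are α-branched, retro-aldol cleavage should stay slow because it would have to expel an ester or carboxylate enolate, and cold acidification frees the diacid without touching the carbinol.

**Step 7**
Reactants: 15 2-hydroxy-3-[(15S)-15-hydroxyhexadecyl]-2-methylbutanedioic acid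
Product: 17 (2S)-16-(4-methyl-2,5-dioxo-2,5-dihydrofuran-3-yl)hexadecan-2-yl acetate (target), via acetoxysuccinic anhydride 16 (not isolated)
Conditions: Ac2O (solvent), NaOAc (0.5 equiv), 120 °C; evaporation, non-aqueous work-up
Reagents that add atoms: acetic anhydride, CC(=O)OC(C)=O
Why: Hot Ac2O turns the 1,4-diacid through a mixed anhydride into the five-membered cyclic anhydride and acetylates both hydroxyls to give 16, after which acetate removes the ring C–H α to a carbonyl and expels the β-acetoxy group (E1cB), so every diastereomer should converge on the tetrasubstituted, doubly conjugated maleic anhydride alkene as in the classical dehydration of citramalic-type acids, while O-acetylation of the secondary alcohol retains the (S) configuration.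

**Compound list**
1 | (S)-propylene oxide, (2S)-2-methyloxirane | C[C@H]1CO1 | starting material
2 | but-3-enylmagnesium bromide (THF solution) | C=CCC[Mg]Br | starting material
3 | bromomagnesium (2S)-hept-6-en-2-olate | Br[Mg]O[C@@H](C)CCCC=C | intermediate
4 | (2S)-hept-6-en-2-ol | O[C@@H](C)CCCC=C | intermediate
5 | tert-butyl[(2S)-hept-6-en-2-yloxy]dimethylsilane | CC(C)(C)[Si](C)(C)O[C@@H](C)CCCC=C | intermediate
6 | methyl 11-bromoundecanoate | COC(=O)CCCCCCCCCCBr | starting material
7 | 9-[(6S)-6-(tert-butyldimethylsilyloxy)heptyl]-9-borabicyclo[3.3.1]nonane | CC(C)(C)[Si](C)(C)O[C@@H](C)CCCCCB1C2CCCC1CCC2 | intermediate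
8 | methyl (17S)-17-(tert-butyldimethylsilyloxy)octadecanoate | CC(C)(C)[Si](C)(C)O[C@@H](C)CCCCCCCCCCCCCCCC(=O)OC | intermediate
9 | methyl pyruvate | CC(=O)C(=O)OC | starting material
10 | lithium enolate of 8 (chain trans to OLi) | CC(C)(C)[Si](C)(C)O[C@@H](C)CCCCCCCCCCCCCC/C=C(/O[Li])OC | intermediate
11 | lithium aldolate of 12 (diastereomer mixture at C2/C3) | CC(C)(C)[Si](C)(C)O[C@@H](C)CCCCCCCCCCCCCCC(C(=O)OC)C(C)(O[Li])C(=O)OC | intermediate
12 | dimethyl 2-hydroxy-2-methyl-3-[(15S)-15-(tert-butyldimethylsilyloxy)hexadecyl]butanedioate (diastereomer mixture at C2/C3) | CC(C)(C)[Si](C)(C)O[C@@H](C)CCCCCCCCCCCCCCC(C(=O)OC)C(C)(O)C(=O)OC | intermediate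
13 | dimethyl 2-hydroxy-3-[(15S)-15-hydroxyhexadecyl]-2-methylbutanedioate (diastereomer mixture at C2/C3) | O[C@@H](C)CCCCCCCCCCCCCCC(C(=O)OC)C(C)(O)C(=O)OC | intermediate
14 | disodium 2-hydroxy-3-[(15S)-15-hydroxyhexadecyl]-2-methylbutanedioate | O[C@@H](C)CCCCCCCCCCCCCCC(C(=O)[O-])C(C)(O)C(=O)[O-].[Na+].[Na+] | intermediate
15 | 2-hydroxy-3-[(15S)-15-hydroxyhexadecyl]-2-methylbutanedioic acid (diastereomer mixture at C2/C3) | O[C@@H](C)CCCCCCCCCCCCCCC(C(=O)O)C(C)(O)C(=O)O | intermediate
16 | (2S)-16-(4-acetoxy-4-methyl-2,5-dioxooxolan-3-yl)hexadecan-2-yl acetate (diastereomer mixture in the ring) | CC(=O)O[C@@H](C)CCCCCCCCCCCCCCC1C(=O)OC(=O)C1(C)OC(C)=O | intermediate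
17 | (2S)-16-(4-methyl-2,5-dioxo-2,5-dihydrofuran-3-yl)hexadecan-2-yl acetate | CC(=O)O[C@@H](C)CCCCCCCCCCCCCCC1=C(C)C(=O)OC1=O | target

**Total step count:** 7. **Longest linear sequence:** 7 steps (from 1). Compounds 2, 6 and 9 enter as purchased materials.

**Steps most likely to fail**

Step 4. The enolate may act as a base toward the acidic CH3 of the pyruvate instead of adding to its ketone. That would return the ester and set off pyruvate self-condensation. The aldolate may also revert if the mixture warms before the quench. The fallback sets out from 8 and replaces the basic nucleophile by a neutral one.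
- The enolate is trapped with TMSCl (LiN(iPr)2, TMSCl, THF, −78 °C) as the methyl trimethylsilyl ketene acetal F1.
- Methyl pyruvate 9 is pre-complexed with TiCl4 in CH2Cl2 at −78 °C. Chelation through the ketone and ester oxygens activates the ketone selectively.
- F1 is then added (Mukaiyama aldol addition). No proton transfer is possible, and the secondary TBS ether should tolerate the short cold contact with TiCl4.
- Aqueous work-up frees the tertiary hydroxyl, and the route is rejoined at 12.

Step 7. The free β-hydroxy or β-acetoxy acid may fragment with loss of CO2 before the ring closes. Elimination may stall at the acetoxy anhydride stage, or the material may darken during long heating in Ac2O. The fallback sets out from 12 and moves the dehydration to the diester stage.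
- SOCl2/pyridine (0 °C → rt) is followed by DBU in toluene at 80 °C to bring all alkene isomers into conjugation. This should give the dimethyl 2-methyl-3-[(15S)-15-(tert-butyldimethylsilyloxy)hexadecyl]but-2-enedioate F2 as an E/Z mixture.
- NaOH in MeOH/THF/H2O at reflux, then 2 M HCl in THF at rt, hydrolyses both esters and removes the silyl group. The Z-diacid then closes spontaneously to the 3-[(15S)-15-hydroxyhexadecyl]-4-methylfuran-2,5-dione F3.
- Ac2O/pyridine/DMAP acetylates the carbinol, and gentle warming should draw any remaining E-diacid into the ring. The route is rejoined at 17.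

Step 3. β-Hydride elimination from the alkylpalladium intermediate, hydrodehalogenation of the bromo ester, slow transmetalation from boron, or oxidation of the phosphine may erode the sp3–sp3 coupling. The fallback sets out from 1 and builds the chain by olefin metathesis and saturation.
- Epoxide 1 is opened with hex-5-enylmagnesium bromide (from 6-bromohex-1-ene and Mg; CuI cat., THF) to (2S)-non-8-en-2-ol F4.
- Silylation (TBSCl, imidazole) gives tert-butyl[(2S)-non-8-en-2-yloxy]dimethylsilane F5.
- Cross-metathesis with excess commercial methyl undec-10-enoate (second-generation Grubbs catalyst, CH2Cl2, reflux, 1,4-benzoquinone against chain-walking) should give methyl (17S)-17-(tert-butyldimethylsilyloxy)octadec-10-enoate F6 as an E/Z mixture. It should be separable from both homodimers by polarity.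
- Hydrogenation (H2, Pd/C, EtOAc) rejoins the route at 8.

**Further compounds**
F1 | step 4 | methyl trimethylsilyl ketene acetal of 8 | CC(C)(C)[Si](C)(C)O[C@@H](C)CCCCCCCCCCCCCC/C=C(/O[Si](C)(C)C)OC
F2 | step 7 | dimethyl 2-methyl-3-[(15S)-15-(tert-butyldimethylsilyloxy)hexadecyl]but-2-enedioate (E/Z mixture) | CC(C)(C)[Si](C)(C)O[C@@H](C)CCCCCCCCCCCCCCC(C(=O)OC)=C(C)C(=O)OC
F3 | step 7 | 3-[(15S)-15-hydroxyhexadecyl]-4-methylfuran-2,5-dione | O[C@@H](C)CCCCCCCCCCCCCCC1=C(C)C(=O)OC1=O
F4 | step 3 | (2S)-non-8-en-2-ol | O[C@@H](C)CCCCCC=C
F5 | step 3 | tert-butyl[(2S)-non-8-en-2-yloxy]dimethylsilane | CC(C)(C)[Si](C)(C)O[C@@H](C)CCCCCC=C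
F6 | step 3 | methyl (17S)-17-(tert-butyldimethylsilyloxy)octadec-10-enoate (E/Z mixture) | CC(C)(C)[Si](C)(C)O[C@@H](C)CCCCCC=CCCCCCCCCC(=O)OC
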